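The easy step first: X, under the enzyme L, becomes the product Q, and Q then turns reversibly into the other product E. In the larch run 94.3% of the X charged is already Q or E at 0.667 h.

common to all: L 0.0079 mol%
- larch: X 0.022 M; run made earlier
- oak: X 0.011 M; run made earlier
- ash: X 0.017 M; run made earlier
- north: X 0.022 M; one stirred flow tank at steady state, fed with the mixture as stated, mean residence time 8.0 h
- north-east: X 0.022 M (fed, over 4.00 h); a stirred flask in which X is dosed at a steady rate over 4.00 h without added volume, worked up at 8.0 h; time 8.0 h
- south-west: X 0.022 M; one stirred flow tank at steady state, fed with the mixture as stated, mean residence time 24.0 h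
- west: X 0.022 M; a closed flask charged with all of it at once and left for 8.0 h; time 8.0 h

| run | time / h | Q / % | E / % |
|---|---|---|---|
| larch | 0.667 | 78.5 | 15.8 |
| larch | 1.33 | 70.3 | 31.2 |
| larch | 2.50 | 57.2 | 43.2 |
| larch | 4.00 | 51.5 | 50.5 |
| larch | 8.00 | 48.4 | 52.1 |
| oak | 2.00 | 60.8 | 40.2 |
| oak | 4.00 | 50.9 | 51.0 |
| oak | 6.00 | 50.3 | 50.7 |
| oak | 8.00 | 48.6 | 52.9 |
| oak | 10.0 | 47.8 | 52.2 |
| ash | 2.00 | 59.7 | 40.1 |
| ash | 4.00 | 50.0 | 49.1 |
| ash | 6.00 | 48.0 | 53.1 |
| ash | 8.00 | 45.9 | 53.8 |
| ash | 10.0 | 47.3 | 52.9 |

(scatter of a reading: 1 percentage point)

- the stated concentrations are those of everything mixed, before any reaction; amounts are the same in each set-up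
- on the list of suspects stand: X + L -> Q + L; Q <-> E
- the feed brings no volume worth counting
- the earlier runs were made in a closed, stirred flask

- the set-up with the highest share of Q in all that became Q or E, at the outlet or at the end ("none" if the first two lie within 2 percentage points) (north / north-east / south-west / west / none)
- share of Q in all that became Q or E, at the outlet or at the end, north
- share of Q in all that became Q or E, at the outlet or at the end, north-east
- share of Q in all that became Q or E, at the outlet or at the end, south-west
- share of Q in all that became Q or E, at the outlet or at the end, west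

Oak looks like larch with half the X, and at 4.00 h larch reads Q 51.5% and oak 50.9%, a gap of 0.6 percentage points against a scatter of 1 point. So I read the fall of Q as first order, and both runs sink towards one plateau. The last readings of the three runs average s∞ = 47.8%.

Oak at 2.00 h still holds Q 60.8%, and from that reading I get the relaxation time θ, in which the excess of Q over s∞ shrinks by a factor e: 1.44 h. The larch reading at 0.667 h comes sooner than that, so in my reckoning I count X as turned to Q at once. The ratio N = stay/θ, with the stay being the time in a flask or the mean residence time of a tank, then marks the crossing from kinetic to thermodynamic control, at N near one.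

North and west both have N = 5.57, but they treat it differently. With X turned at once and a first-order fall, a closed flask shrinks the excess by exp(−N), while a tank, mixing young and old, shrinks it by 1/(1+N). So I reckon west 48.0% and north 55.8%. South-west comes to 50.8%, and north-east, averaging over the ages of the dose, to 48.9%. North leads by 5 points.

The forecast names north, with north 55.9%, north-east 49.1%, south-west 50.9% and west 48.2%, its north lying 0.10 points from mine, on the ground that the tank share “does not depend on the rate of the X step”.

The flask gives north: north 54.8%, north-east 48.4%, south-west 50.3%, west 47.7%.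

    X + L → Q + L, rate k1*[X]*[L]/(1 + ([X]/Km1) + ([Q]/Kp1)) (14.4 mM, 1.44 mM, k = 4.77 × 10⁵ M⁻¹ min⁻¹)
    Q ⇌ E (K = 1.10, k = 0.00684 min⁻¹)

My north stands 1.00 point above the flask. With θ = 1.44 h, north and west share one N, yet north ends 7.1 points higher. West read earlier, at 3.0 h, has N = 2.08, so exp(−N) gives me 54.3%. In that flask Q, not E, holds most of the charge, and its share reads 53.5%.

The data stem from a simulated flask for an exercise; the scatter is artificial.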